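**Plan**
- **Cuts, in retrosynthetic order:** first the 7-O–CH3 bond and two MOM ethers. Then C3–C4 of ring C (with the C2–H bond), O1–C2, C4a–CHO and the two C–CH3 bonds of the carbinol. Last come the C8–CH2 and aryl ester bonds of a dihydrocoumarin made from phloroglucinol and acrylic acid.
- **Enabling feature:** in ring C the C3 methylene lies between the C4 ketone and C2, which carries O1, phenyl and one hydrogen. This array results when a formyl C4–H bond adds across an enol ether O1–C2(Ph)=C3H2 attached at C8a of ring A.
- **Forward order:** ring A is bought. A temporary lactone ring fixes the C8 chain and masks only the oxygen that becomes O1. Grignard opening, ortho-formylation at C4a and O-alkenylation follow, and ring C closes in step 6.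
- **Stereochemistry:** C2 is the only stereocentre. The chiral bisphosphine on rhodium sets it in step 6, and only acidic or neutral conditions follow.
- **Methyl ether last:** the chelated 5-OH and the free 7-OH of the flavanone differ sharply, whereas the two phenols of the dihydrocoumarin do not.

Key step: step 6

Assumption: DTBM-SEGPHOS is used as the ligand antipode that leads to (S) at C2. The sense of induction cannot be derived with certainty for this substrate class, so that antipode is assigned by a test reaction.

Step 1
Reactants: 1 phloroglucinol; 2 acrylic acid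
Product: 4 5,7-dihydroxychroman-2-one, via 3,5-dihydroxyphenyl acrylate 3 (not isolated)
Conditions: 2 (1.0 equiv), Amberlyst-15 (sulfonic acid resin), toluene, reflux, Dean–Stark
Reagents that add atoms: none
Why: Acid-catalysed esterification followed by intramolecular Friedel–Crafts conjugate alkylation is the established route from activated phenols and acrylic acid to 3,4-dihydrocoumarins; the threefold symmetry of 1 leaves no regiochemical choice, and one equivalent of 2 restrains a second annulation.

Step 2
Reactants: 4 5,7-dihydroxychroman-2-one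
Product: 5 5,7-bis(methoxymethoxy)chroman-2-one
Conditions: MOMCl (2.6 equiv), i-Pr2NEt (3 equiv), CH2Cl2/DMF, 0 °C → rt
Reagents that add atoms: chloromethyl methyl ether (MOMCl), COCCl
Why: Standard MOM etherification of phenols with a hard electrophile and an amine base caps both hydroxyls alike, so no discrimination between them is needed, C-alkylation of the electron-rich ring is avoided and the lactone stays closed.

Step 3
Reactants: 5 5,7-bis(methoxymethoxy)chroman-2-one; 6 methylmagnesium bromide
Product: 8 2-(3-hydroxy-3-methylbutyl)-3,5-bis(methoxymethoxy)phenol, via ring-opened methyl ketone 7 (not isolated)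
Conditions: 6 (3.5 equiv), THF, 0 °C → rt; sat. aq. NH4Cl
Reagents that add atoms: none
Why: Double Grignard addition to a dihydrocoumarin, the classical entry to 2-(3-hydroxy-3-methylbutyl)phenols, builds the carbinol and frees only the oxygen that becomes O1, while MOM ethers are inert and the NH4Cl quench avoids acid-induced chroman formation.

Step 4
Reactants: 8 2-(3-hydroxy-3-methylbutyl)-3,5-bis(methoxymethoxy)phenol
Product: 10 2-hydroxy-3-(3-hydroxy-3-methylbutyl)-4,6-bis(methoxymethoxy)benzaldehyde, via salicyl alcohol 9 (not isolated)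
Conditions: MgCl2 (anhydrous), Et3N, (CH2O)n, MeCN, reflux; cold aq. citric acid
Reagents that add atoms: paraformaldehyde, counted as formaldehyde, C=O
Why: In the Casnati–Skattebøl ortho-formylation the magnesium phenoxide delivers formaldehyde only to an ortho carbon, the sole free ortho position is the future C4a, and hydride transfer from the salicyl alkoxide to a second formaldehyde gives the aldehyde, with the tertiary alcohol and MOM ethers as spectators in the basic medium.

Step 5
Reactants: 10 2-hydroxy-3-(3-hydroxy-3-methylbutyl)-4,6-bis(methoxymethoxy)benzaldehyde; 11 4,4,5,5-tetramethyl-2-(1-phenylvinyl)-1,3,2-dioxaborolane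
Product: 12 3-(3-hydroxy-3-methylbutyl)-4,6-bis(methoxymethoxy)-2-(1-phenylvinyloxy)benzaldehyde
Conditions: 11 (2.5 equiv), Cu(OAc)2 (2 equiv), pyridine (5 equiv), 4 Å MS, CH2Cl2, dry air, rt; chromatography on Et3N-deactivated silica
Reagents that add atoms: none
Why: Chan–Lam oxidative C–O coupling of phenols with alkenylboron reagents is a known route to aryl vinyl ethers that runs at room temperature in a weakly basic medium tolerated by the aldehyde and MOM groups; the phenoxide is pre-bound to copper as a salicylaldehydate chelate and the tertiary alcohol is too hindered to compete.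

Step 6
Reactants: 12 3-(3-hydroxy-3-methylbutyl)-4,6-bis(methoxymethoxy)-2-(1-phenylvinyloxy)benzaldehyde
Product: 13 (2S)-8-(3-hydroxy-3-methylbutyl)-5,7-bis(methoxymethoxy)-2-phenylchroman-4-one
Conditions: [Rh(cod)Cl]2 (2.5 mol %), DTBM-SEGPHOS (5 mol %, antipode that gives the 2S ketone), NaB[3,5-(CF3)2C6H3]4 (5 mol %), THF, 60 °C, argon
Reagents that add atoms: none
Why: Proposed new method: the cationic monovalent rhodium bisphosphine should insert into the formyl C–H bond of 12 to give an acyl hydride of trivalent rhodium, the tethered enol ether binds, hydride migrates to C2 while rhodium takes the C3 methylene, and reductive elimination from the seven-membered acyl alkyl rhodacycle forms C3–C4 and frees the catalyst. The closest known reaction type is the rhodium-catalysed enantioselective intramolecular hydroacylation of 1,1-disubstituted alkenes in ortho-allylbenzaldehydes, which gives six-membered benzo-fused ketones; 12 is their analogue with O1 in place of the benzylic CH2, and an aryl enol ether has not yet served as the alkene. Ring C closes in a formal 6-endo-trig mode, the acyl carbon C4 joining the alkene terminus. C2, the only new stereocentre, is controlled by the axially chiral bisphosphine, whose aryl quadrants decide which face of the bound alkene receives the hydride. The step needs endo regioselectivity over the 5-exo route to a 2-methyl-2-phenylbenzofuran-3-one and must outpace decarbonylation: the 1,1-disubstitution penalises the tertiary alkyl rhodium and the quaternary-centre-forming elimination of the exo route, the short O1 tether together with the hemilabile ortho MOM oxygen keeps the acyl hydride saturated, and the alkene has no allylic hydrogen through which it could isomerise. The sodium borate abstracts chloride without releasing acid, so the enol ether and MOM groups survive, the hindered tertiary alcohol can stay free, and the neutral aprotic medium gives the β-aryloxy ketone no path to racemise by retro-oxa-Michael opening.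

Step 7
Reactants: 13 (2S)-8-(3-hydroxy-3-methylbutyl)-5,7-bis(methoxymethoxy)-2-phenylchroman-4-one
Product: 14 (2S)-5,7-dihydroxy-8-(3-hydroxy-3-methylbutyl)-2-phenylchroman-4-one
Conditions: HCl (1.25 M in MeOH), 0 °C → rt, stopped as soon as 13 is consumed
Reagents that add atoms: none
Why: Acid-catalysed acetal exchange is the standard cleavage of phenolic MOM ethers (the 5-O-MOM next to the carbonyl goes first); at room temperature ionisation of an unactivated tertiary alcohol should be much slower, and C2 should hold because flavanone ring opening is a base-driven process.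

Step 8
Reactants: 14 (2S)-5,7-dihydroxy-8-(3-hydroxy-3-methylbutyl)-2-phenylchroman-4-one
Product: 15 (2S)-5-hydroxy-8-(3-hydroxy-3-methylbutyl)-7-methoxy-2-phenylchroman-4-one (target CNP0160063.1)
Conditions: MeOH (1.1 equiv), PPh3, DIAD, THF, 0 °C → rt
Reagents that add atoms: methanol, CO
Why: In this Mitsunobu O-methylation the acidic 7-OH para to the acyl group reacts while the 5-OH hydrogen-bonded to C4=O and the tertiary alcohol stay untouched, which is the well-known 7-selectivity of 5,7-dihydroxyflavanones, and the nearly neutral medium protects C2.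

**Compound list**
1 | phloroglucinol | Oc1cc(O)cc(O)c1 | starting material
2 | acrylic acid | C=CC(=O)O | starting material
3 | 3,5-dihydroxyphenyl acrylate | C=CC(=O)Oc1cc(O)cc(O)c1 | intermediate
4 | 5,7-dihydroxychroman-2-one | O=C1CCc2c(O)cc(O)cc2O1 | intermediate
5 | 5,7-bis(methoxymethoxy)chroman-2-one | O=C1CCc2c(OCOC)cc(OCOC)cc2O1 | intermediate
6 | methylmagnesium bromide | C[Mg]Br | starting material
7 | 4-[2-hydroxy-4,6-bis(methoxymethoxy)phenyl]butan-2-one (present as its magnesium phenoxide) | CC(=O)CCc1c(O)cc(OCOC)cc1OCOC | intermediate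
8 | 2-(3-hydroxy-3-methylbutyl)-3,5-bis(methoxymethoxy)phenol | CC(C)(O)CCc1c(O)cc(OCOC)cc1OCOC | intermediate
9 | 2-(hydroxymethyl)-6-(3-hydroxy-3-methylbutyl)-3,5-bis(methoxymethoxy)phenol | CC(C)(O)CCc1c(O)c(CO)c(OCOC)cc1OCOC | intermediate
10 | 2-hydroxy-3-(3-hydroxy-3-methylbutyl)-4,6-bis(methoxymethoxy)benzaldehyde | CC(C)(O)CCc1c(O)c(C=O)c(OCOC)cc1OCOC | intermediate
11 | 4,4,5,5-tetramethyl-2-(1-phenylvinyl)-1,3,2-dioxaborolane | C=C(B1OC(C)(C)C(C)(C)O1)c1ccccc1 | starting material
12 | 3-(3-hydroxy-3-methylbutyl)-4,6-bis(methoxymethoxy)-2-(1-phenylvinyloxy)benzaldehyde | C=C(Oc1c(CCC(C)(C)O)c(OCOC)cc(OCOC)c1C=O)c1ccccc1 | intermediate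
13 | (2S)-8-(3-hydroxy-3-methylbutyl)-5,7-bis(methoxymethoxy)-2-phenylchroman-4-one | CC(C)(O)CCc1c(OCOC)cc(OCOC)c2c1O[C@H](c1ccccc1)CC2=O | intermediate
14 | (2S)-5,7-dihydroxy-8-(3-hydroxy-3-methylbutyl)-2-phenylchroman-4-one | CC(C)(O)CCc1c(O)cc(O)c2c1O[C@H](c1ccccc1)CC2=O | intermediate
15 | (2S)-5-hydroxy-8-(3-hydroxy-3-methylbutyl)-7-methoxy-2-phenylchroman-4-one | COc1cc(O)c2c(c1CCC(C)(C)O)O[C@H](c1ccccc1)CC2=O | target

Total step count: 8
Longest linear sequence: 8 steps (from 1 to 15)

**Steps most likely to fail**

1. **Step 6.**
   - **Risk:** rhodium insertion into the formyl C–H bond of an electron-rich aldehyde flanked by two ortho oxygens may be slow. Decarbonylation, exo closure or cleavage of the enol ether could then take over. Face selection on an aryl enol ether is also untested.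
   - **Fallback (known chemistry, sets out from 10, returns at 13):** excess ethynylmagnesium bromide in THF should add to 10 to give racemic 2-(1-hydroxyprop-2-yn-1-yl)-6-(3-hydroxy-3-methylbutyl)-3,5-bis(methoxymethoxy)phenol F1. MnO2 in CH2Cl2 should oxidise it to 1-[2-hydroxy-3-(3-hydroxy-3-methylbutyl)-4,6-bis(methoxymethoxy)phenyl]prop-2-yn-1-one F2. Catalytic Et2NH in EtOH should close this ynone by 6-endo-dig oxa-Michael addition to 8-(3-hydroxy-3-methylbutyl)-5,7-bis(methoxymethoxy)-4H-chromen-4-one F3. The established rhodium-catalysed asymmetric 1,4-addition of phenylboronic acid to chromones ([RhCl(C2H4)2]2, an electron-poor chiral MeO-BIPHEP-type bisphosphine, toluene/water) should then set C2 and give 13.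

2. **Step 5.**
   - **Risk:** the phenol is flanked by the side chain and the formyl group and is hydrogen-bonded, so C–O coupling may be slow. Protodeboronation, homocoupling or acetoxylation could then consume the boronate.
   - **Fallback (sets out from 10, returns at 12):** Mitsunobu etherification of 10 with racemic 2-chloro-1-phenylethanol (PPh3, DIAD, toluene) should give 2-(2-chloro-1-phenylethoxy)-3-(3-hydroxy-3-methylbutyl)-4,6-bis(methoxymethoxy)benzaldehyde F4. t-BuOK in THF at 0 °C should then remove HCl by E2 loss of the benzylic hydrogen to give 12.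

3. **Step 7.**
   - **Risk:** the acid may ionise the tertiary alcohol. The cation could be captured by the liberated 7-OH (closure to a dimethylchroman ring) or lose a proton. Prolonged exposure could also erode the configuration at C2.
   - **Fallback (sets out from 4, returns at 14):** this replaces acid-labile protection by hydrogenolysis.
     - BnBr and K2CO3 in acetone should give 5,7-bis(benzyloxy)chroman-2-one F5.
     - MeMgBr should open it through 4-[2,4-bis(benzyloxy)-6-hydroxyphenyl]butan-2-one F6 to 3,5-bis(benzyloxy)-2-(3-hydroxy-3-methylbutyl)phenol F7.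
     - MgCl2, Et3N and paraformaldehyde should lead through 3,5-bis(benzyloxy)-2-(hydroxymethyl)-6-(3-hydroxy-3-methylbutyl)phenol F8 to 4,6-bis(benzyloxy)-2-hydroxy-3-(3-hydroxy-3-methylbutyl)benzaldehyde F9.
     - Cu(OAc)2 and 11 should give 4,6-bis(benzyloxy)-3-(3-hydroxy-3-methylbutyl)-2-(1-phenylvinyloxy)benzaldehyde F10.
     - The catalyst of step 6 should cyclise it to (2S)-5,7-bis(benzyloxy)-8-(3-hydroxy-3-methylbutyl)-2-phenylchroman-4-one F11.
     - H2 over Pd/C in EtOAc at rt should free both phenols under neutral conditions to give 14.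

**Further compounds**
F1 | step 6 | 2-(1-hydroxyprop-2-yn-1-yl)-6-(3-hydroxy-3-methylbutyl)-3,5-bis(methoxymethoxy)phenol (racemic) | C#CC(O)c1c(O)c(CCC(C)(C)O)c(OCOC)cc1OCOC
F2 | step 6 | 1-[2-hydroxy-3-(3-hydroxy-3-methylbutyl)-4,6-bis(methoxymethoxy)phenyl]prop-2-yn-1-one | C#CC(=O)c1c(O)c(CCC(C)(C)O)c(OCOC)cc1OCOC
F3 | step 6 | 8-(3-hydroxy-3-methylbutyl)-5,7-bis(methoxymethoxy)-4H-chromen-4-one | O=C1C=COc2c1c(OCOC)cc(OCOC)c2CCC(C)(C)O
F4 | step 5 | 2-(2-chloro-1-phenylethoxy)-3-(3-hydroxy-3-methylbutyl)-4,6-bis(methoxymethoxy)benzaldehyde (racemic) | O=Cc1c(OCOC)cc(OCOC)c(CCC(C)(C)O)c1OC(CCl)c1ccccc1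
F5 | step 7 | 5,7-bis(benzyloxy)chroman-2-one | O=C1CCc2c(OCc3ccccc3)cc(OCc3ccccc3)cc2O1
F6 | step 7 | 4-[2,4-bis(benzyloxy)-6-hydroxyphenyl]butan-2-one | CC(=O)CCc1c(O)cc(OCc2ccccc2)cc1OCc1ccccc1
F7 | step 7 | 3,5-bis(benzyloxy)-2-(3-hydroxy-3-methylbutyl)phenol | CC(C)(O)CCc1c(O)cc(OCc2ccccc2)cc1OCc1ccccc1
F8 | step 7 | 3,5-bis(benzyloxy)-2-(hydroxymethyl)-6-(3-hydroxy-3-methylbutyl)phenol | CC(C)(O)CCc1c(O)c(CO)c(OCc2ccccc2)cc1OCc1ccccc1
F9 | step 7 | 4,6-bis(benzyloxy)-2-hydroxy-3-(3-hydroxy-3-methylbutyl)benzaldehyde | CC(C)(O)CCc1c(O)c(C=O)c(OCc2ccccc2)cc1OCc1ccccc1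
F10 | step 7 | 4,6-bis(benzyloxy)-3-(3-hydroxy-3-methylbutyl)-2-(1-phenylvinyloxy)benzaldehyde | C=C(Oc1c(CCC(C)(C)O)c(OCc2ccccc2)cc(OCc2ccccc2)c1C=O)c1ccccc1
F11 | step 7 | (2S)-5,7-bis(benzyloxy)-8-(3-hydroxy-3-methylbutyl)-2-phenylchroman-4-one | CC(C)(O)CCc1c(OCc2ccccc2)cc(OCc2ccccc2)c2c1O[C@H](c1ccccc1)CC2=O
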